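(The data were generated by integration on assumed constants.)

Follow the split.

in all of them: starting material 0.65 M; free catalyst 0.2 mol%
- eta: partner 2 equiv; capture agent 0.65 M; the very flask that is asked about, followed so far
- epsilon: partner 2 equiv; capture agent 0.33 M; run made earlier
- flask: partner 2.00 equiv; capture agent 0.650 M; time 20 min

| run | time / min | product / % | trapped intermediate / % |
|---|---|---|---|
| eta | 0.500 | 6.0 | 24.5 |
| eta | 0.833 | 10.6 | 39.6 |
| eta | 1.33 | 14.0 | 52.3 |
| eta | 2.00 | 16.9 | 61.4 |
| eta | 4.00 | 19.9 | 72.4 |
| eta | 6.00 | 19.9 | 75.4 |
| epsilon | 0.500 | 8.1 | 16.3 |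
| epsilon | 1.50 | 22.0 | 37.2 |
| epsilon | 3.00 | 31.8 | 45.7 |
| epsilon | 4.00 | 35.5 | 48.0 |
| epsilon | 6.00 | 38.7 | 49.4 |
| epsilon | 8.00 | 39.4 | 49.7 |

(readings scatter by 0.3 percentage points)

1. ratio of product to trapped intermediate at 6.0 s
2. ratio of product to trapped intermediate at 80 s
3. ratio of product to trapped intermediate at 20 min

Taking one capture agent per trapped intermediate, [capture agent] in runs eta and epsilon can be reckoned from the readings. The split number, a selectivity factor, is the product gained per trapped intermediate gained over an interval, times the mean [capture agent] of that interval. Over the first reading it reads 0.140 M in eta and 0.138 M in epsilon, although eta was charged with twice the capture agent.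

The first chemist calls this number a constant, so that the ratio simply follows [capture agent]. Then eta stands at 0.212 at 6.0 s, and integrating up to the trapped intermediate read at 6.00 min gives a ratio of 0.394.

The second chemist objects. Eta reads 0.264 there, less than that, and epsilon's split number between 3.00 min and 4.00 min reads 0.0410 M, lower than its first value. So in epsilon the number, as read, falls with time, halving about every 1.86 min.

I side with the second. Carried back to the middle of the first 6.0 s, the split number, product gained per trapped intermediate gained times mean [capture agent], is 0.148 M. Dividing by the charge gives me 0.228 at 6.0 s. For 80 s I keep eta's reading, 0.268, and for 20 min the reading 0.264; eta's product reads 19.9 % at 4.00 min and 19.9 % at 6.00 min.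

The forecast gave 0.22, 0.27 and 0.27, judging that the levelling off “looks like the catalyst dying”.

The simulation gives 0.255, 0.269 and 0.262.

    partner + catalyst intermediate → free catalyst + product (k = 7.50 M⁻¹ s⁻¹)
    free catalyst + open intermediate ⇌ catalyst intermediate (K = 3.20 M⁻¹, k = 45.0 M⁻¹ s⁻¹)
    starting material + free catalyst → free catalyst + open intermediate (k = 19.0 M⁻¹ s⁻¹)
    free catalyst → spent catalyst (k = 0.00740 s⁻¹)
    open intermediate + capture agent → trapped intermediate (k = 0.130 M⁻¹ s⁻¹)

The ratio at 6.0 s, times the charge of capture agent, gives 0.166 M, higher than my 0.148 M. The first chemist's constant has its region at one early moment, with flasks differing in [capture agent]. In the neighbouring flask, charged with 0.26 M of capture agent, 0.166 M over that charge gives 0.638 at 6.0 s, and that flask gives 0.633. Its ratio then reaches 0.759 at 80 s. In that flask at 20 min, capture agent stands at 0 % of its charge, open intermediate at 8.75 % and product at 47.7 % of the starting material charged, and the ratio at 1.19.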